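## The problem

The target is a B-type procyanidin tetramer in which four flavan-3-ol units (numbered 1 to 4 from the catechin end) are joined only by three C4–aryl bonds. Two of these bonds run from C4 to C8 of the next ring A, the position a flavan C4 cation prefers, but the third runs from C4 of unit 1 to C6 of unit 2, a position this chemistry normally avoids, so the regiochemistry of that one bond is the central difficulty. Of the eleven stereocentres, C2 and C3 of units 1, 3 and 4 can be bought with catechin and epicatechin, whereas nothing in the molecule controls C2 and C3 of a unit that is built and not bought. Each C4 centre is set by its neighbour: C4 of unit 1 trans to the equatorial C3 oxygen of a 2,3-trans ring, and C4 of units 2 and 3 trans to the axial C3 oxygen of a 2,3-cis ring. The free polyphenol is easily oxidised, its interflavan bonds cleave in strong protic acid, its C2 centres epimerise in base, and every ring A is a phloroglucinol-type nucleophile that can capture a C4 cation of its own precursor. The hydroxyl groups must therefore stay masked as benzyl ethers until a final neutral hydrogenolysis, and each C–C bond must form under mild Lewis acid at low temperature. The enabling feature is that C6 of unit 2 is para to O1 across ring A: if ring C of unit 2 is closed last, at C4–C4a, the open precursor is an O1-linked 3,5-dioxygenated aryl ether with unit 1 para to the ether oxygen. Its two ortho carbons are equivalent, so closure can only give the 4→6 isomer, and the C2–C3–C4 chain this exposes maps onto the three carbons of (R)-glyceraldehyde.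

## Retrosynthesis

**Global deprotection, 27 from 26.** No skeletal bond is cut; the 18 benzyl ethers of 26 are removed in one hydrogenolysis. Benzyl is preferred to acyl, silyl or methyl protection because it survives the bases and Lewis acids of the route and leaves under neutral conditions. Precursor 26 has the full skeleton but is stable and chromatographable. The forward reaction must cleave every ether without touching the C4–aryl bonds.

**Central interflavan bond, 26 from 21 and 25.** The bond between C4 of unit 2 and C8 of unit 3 is cut. This divides the tetramer into two dimers of similar size and is of the best-behaved type (4β→8 from a 2,3-cis cation). Cutting the unit 3–unit 4 bond last would need a leaving group on a trimer, and cutting the 4→6 bond here would meet the regiochemical problem directly. The forward step needs the cation from 21 to be captured by C8 of the upper unit of 25, trans to the C3 benzyloxy group, faster than by any ring A of 21 itself.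

**Lower dimer, 25 from 24 and 23.** The unit 3 C4–unit 4 C8 bond is cut. Both halves derive from one monomer, 23, made from (−)-epicatechin 22; the electrophile 24 is 23 oxidised at C4 in the presence of 2-ethoxyethanol 3. This is the standard bond of procyanidin chemistry and only asks for an excess of 23.

**Ring C of unit 2, 21 from 19 and 3.** The C4–C4a bond of unit 2 is cut, together with the C4 ether. The neighbouring cut, unit 1 C4 to unit 2 C6, would require C6-selective arylation of an intact epicatechin ring, which has no inherent bias. The chosen cut makes ring A of unit 2 a para-substituted aryl ether with two equivalent ortho carbons. Aldehyde 19 is acyclic in unit 2 and already carries C2 and C3. The forward step needs cyclisation to outrun enolisation of the aldehyde, and the first-formed flavan-4-ol 20 must be intercepted by 3 before it arylates another molecule.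

**Side-chain adjustment, 19 back to 14.** No skeletal bond is cut. The aldehyde comes from primary alcohol 18, and the secondary benzyl ether requires the primary hydroxyl to be masked first (silyl ethers 17 and 16). Diol 15 comes from the acetonide 14 that the chiral pool supplies. The order is dictated by the need to tell the two hydroxyls apart.

**Aryl ether O1–C2, 14 from 13 and 9.** The benzylic C–O bond is cut and formed forward with inversion. This lets the readily available anti carbinol 13 serve, although the ring needs the syn arrangement. Opening a cis-epoxide with the phenol would give the same relationship, but such epoxides are poorly accessible in high enantiopurity. The fragments are phenol 9 (unit 1 plus the future ring A) and carbinol 13 (ring B plus three carbons). The forward reaction must be a clean SN2 displacement at an electron-rich benzylic carbon.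

**Carbinol, 13 from 10 and 11.** The bond from C2 of unit 2 to ring B is cut. The Grignard reagent 12 from bromide 10 adds to (R)-glyceraldehyde acetonide 11, which supplies C3 of unit 2 directly and controls C2 by Felkin addition. Both precursors are commercial.

**Unit 1 to ring A of unit 2, 9 from 5 and 7.** The C4–aryl bond of unit 1 is cut. The catechin C4 cation from 5 meets silyl ether 7, whose only unhindered nucleophilic carbon is para to the bulky silyloxy group. Ether 5 comes from (+)-catechin 1 through 2 and 4, and 7 from phenol 6. The forward step must be para-selective on the arene and trans-selective (4α) on the flavan.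

## Roads not taken

**Alternative 1:** The unit 3 C4–unit 4 C8 bond is made intramolecular. The two monomers are tied O3 to O3 by an azelate diester in the open precursor A2, and TMSOTf at high dilution closes the 18-membered macrocycle A1. The merit is stoichiometry: one nucleophile per electrophile and no oligomerisation, which is better than the excess of 23 that step 17 of the chosen plan consumes. The weak points are that tether installation, macrocyclisation and tether removal are spent on the most reliable bond in the molecule. A 3-O-acyl group also sits next to the cation, and the 4→6 bond is left unsolved. The chosen plan sets against the better stoichiometry of A1 the recoverability of 23 and three or four fewer steps on that fragment.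

**Alternative 2:** The C2–C3 bond of unit 1 is formed on the assembled tetramer. KOH and CBr2F2 on alumina convert the seven-membered sulfone A4 by Ramberg–Bäcklund extrusion of SO2 into the flav-2-ene A3. Hydroboration anti to the C4 aryl group would then set C2 and C3 of unit 1. The bromine at C8 of unit 2 in A3 is a sound blocking device for C6 selectivity, and in that respect this road is as credible as the symmetry argument of the chosen plan. Its weakness is that unit 1 is catechin, the one unit that can be bought, and it is built de novo on the largest and most valuable intermediate. Strong base and a halogenating agent act there in the presence of many benzyl ethers and three doubly benzylic C4–H bonds, and A4 itself needs a long preparation. The chosen plan also builds one unit, but does so on small fragments before any interflavan bond to units 3 and 4 exists.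

**Alternative 3:** Ring C of unit 3 is closed at C4–C4a. BF3·OEt2 opens the trans-epoxide A6 at the carbon bearing the unit-4 aryl group, and an ortho carbon of the 3,5-dibenzyloxyphenyl ether attacks with inversion to give dimer A5 with a free 3-hydroxyl. This uses the same symmetric-ether logic as the chosen plan and has a real advantage: its ring closure sets a lasting C4 stereocentre stereospecifically, whereas the chosen key step creates only a transient one. Against this, the closure is spent on unit 3, whose 4→8 link poses no regiochemical problem. The epoxide carbon is benzylic to the very electron-rich ring A of unit 4, so opening may become SN1-like. Ring A of unit 3 in A5 emerges with both C6 and C8 free for the next coupling, and the 4→6 bond is still unmade. The chosen plan sets its C4 centres later by the well-established trans direction of the C3 substituent and reserves the ring closure for the one bond that cannot be controlled otherwise.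

Key step: step 14

Assumptions and abbreviations:
- 3,5-Bis(benzyloxy)phenol (6) and 4-bromo-1,2-bis(benzyloxy)benzene (10) are taken as catalogue compounds; each is one benzylation away from phloroglucinol or 4-bromocatechol.
- The C4 ethers 4, 5 and 24 are drawn as the 4β epimers; their C4 configuration is lost on ionisation and either epimer serves.
- Bn = benzyl; Ar = 3,4-bis(benzyloxy)phenyl.
- Cat = penta-O-benzylcatechin-4α-yl, i.e. (2R,3S)-3,5,7-tris(benzyloxy)-2-[3,4-bis(benzyloxy)phenyl]chroman-4-yl bonded through C4, trans to the C3 benzyloxy group and cis to the C2 aryl group.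

## Route

Step 1
Reactants: 1 (+)-catechin
Product: 2 5,7,3′,4′-tetra-O-benzyl-(+)-catechin
Conditions: BnBr, K2CO3, DMF, 0 °C → rt
Reagents that add atoms: benzyl bromide, BrCc1ccccc1
Why: Williamson etherification of the four phenols; the weak base K2CO3 leaves the C3 alcohol free and does not epimerise C2.

Step 2
Reactants: 2 5,7,3′,4′-tetra-O-benzyl-(+)-catechin; 3 2-ethoxyethanol
Product: 4 (2R,3S,4S)-4-(2-ethoxyethoxy)-5,7,3′,4′-tetra-O-benzylcatechin
Conditions: DDQ, CH2Cl2, rt
Reagents that add atoms: none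
Why: DDQ oxidation of the benzylic C4 position (hydride abstraction to the ring-A-stabilised cation) with capture by the alcohol present in excess; C2 and C3 are untouched and the C4 configuration is of no consequence.

Step 3
Reactants: 4 (2R,3S,4S)-4-(2-ethoxyethoxy)-5,7,3′,4′-tetra-O-benzylcatechin
Product: 5 (2R,3S,4S)-4-(2-ethoxyethoxy)-3,5,7,3′,4′-penta-O-benzylcatechin
Conditions: NaH, BnBr, Bu4NI (cat.), DMF, 0 °C → rt
Reagents that add atoms: benzyl bromide, BrCc1ccccc1
Why: Williamson benzylation of the secondary alkoxide; the C4 acetal-type ether is stable to base, and the C3 oxygen must be capped before the later Mitsunobu step.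

Step 4
Reactants: 6 3,5-bis(benzyloxy)phenol
Product: 7 [3,5-bis(benzyloxy)phenoxy]tri(propan-2-yl)silane
Conditions: TIPSCl, imidazole, DMF, rt
Reagents that add atoms: chlorotri(propan-2-yl)silane, CC(C)[Si](Cl)(C(C)C)C(C)C
Why: Standard phenol silylation; the bulky triisopropylsilyl group screens both ortho carbons and marks the oxygen that will become O1 of unit 2.

Step 5
Reactants: 5 (2R,3S,4S)-4-(2-ethoxyethoxy)-3,5,7,3′,4′-penta-O-benzylcatechin; 7 [3,5-bis(benzyloxy)phenoxy]tri(propan-2-yl)silane
Product: 8 [4-Cat-3,5-bis(benzyloxy)phenoxy]tri(propan-2-yl)silane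
Conditions: 7 (2 equiv), TMSOTf (0.2 equiv), CH2Cl2, −78 → −40 °C
Reagents that add atoms: none
Why: SN1 Friedel–Crafts arylation: TMSOTf ionises the C4 ether to the ring-A-stabilised cation, and the arene should attack through the carbon para to the silyloxy group because the two ortho carbons are shielded. The nucleophile enters trans to the C3 benzyloxy group of the 2,3-trans ring, setting C4 of unit 1 as 4α.

Step 6
Reactants: 8 [4-Cat-3,5-bis(benzyloxy)phenoxy]tri(propan-2-yl)silane
Product: 9 4-Cat-3,5-bis(benzyloxy)phenol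
Conditions: Bu4NF, AcOH, THF, 0 °C
Reagents that add atoms: none
Why: Fluoride-induced cleavage of the aryl silyl ether, buffered with acetic acid; benzyl ethers and the C4–aryl bond are inert.

Step 7
Reactants: 10 4-bromo-1,2-bis(benzyloxy)benzene; 11 (R)-2,3-O-isopropylideneglyceraldehyde
Product: 13 (S)-[3,4-bis(benzyloxy)phenyl][(4R)-2,2-dimethyl-1,3-dioxolan-4-yl]methanol, via arylmagnesium bromide 12 (not isolated)
Conditions: Mg, THF, rt; then 11, THF, −78 °C; aq. NH4Cl
Reagents that add atoms: none
Why: Grignard formation followed by Felkin–Anh addition to the α-alkoxy aldehyde: the aryl group attacks anti to the dioxolane C–O bond, so the anti (1S) carbinol is the expected major epimer, separable from the syn epimer by chromatography.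

Step 8
Reactants: 13 (S)-[3,4-bis(benzyloxy)phenyl][(4R)-2,2-dimethyl-1,3-dioxolan-4-yl]methanol; 9 4-Cat-3,5-bis(benzyloxy)phenol
Product: 14 (4R)-4-{(R)-Ar[4-Cat-3,5-bis(benzyloxy)phenoxy]methyl}-2,2-dimethyl-1,3-dioxolane
Conditions: 13 (1.5 equiv), PPh3, DIAD, toluene, 0 °C → rt
Reagents that add atoms: none
Why: Mitsunobu etherification: the phenol displaces the alkoxyphosphonium group by SN2 with inversion, turning the (S)-carbinol into the (R)-aryl ether with the syn (2,3-cis) relationship of an epicatechin unit. The adjacent dioxolane oxygen and the non-polar solvent disfavour ionisation of the benzylic centre.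

Step 9
Reactants: 14 (4R)-4-{(R)-Ar[4-Cat-3,5-bis(benzyloxy)phenoxy]methyl}-2,2-dimethyl-1,3-dioxolane
Product: 15 (2R,3R)-3-Ar-3-[4-Cat-3,5-bis(benzyloxy)phenoxy]propane-1,2-diol
Conditions: AcOH/THF/H2O (4:1:1), 40 °C
Reagents that add atoms: none
Why: Acid-catalysed hydrolysis of the acetonide; dilute acetic acid is too weak to ionise the benzylic aryl ether or the C4–aryl bond.

Step 10
Reactants: 15 (2R,3R)-3-Ar-3-[4-Cat-3,5-bis(benzyloxy)phenoxy]propane-1,2-diol
Product: 16 (2R,3R)-3-Ar-3-[4-Cat-3,5-bis(benzyloxy)phenoxy]-1-(tert-butyldiphenylsilyloxy)propan-2-ol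
Conditions: TBDPSCl, imidazole, CH2Cl2, 0 °C
Reagents that add atoms: tert-butyl(chloro)diphenylsilane, CC(C)(C)[Si](Cl)(c1ccccc1)c1ccccc1
Why: Selective silylation of the less hindered primary hydroxyl of a 1,2-diol by a bulky chlorosilane.

Step 11
Reactants: 16 (2R,3R)-3-Ar-3-[4-Cat-3,5-bis(benzyloxy)phenoxy]-1-(tert-butyldiphenylsilyloxy)propan-2-ol
Product: 17 tert-butyl{(2R,3R)-2-(benzyloxy)-3-Ar-3-[4-Cat-3,5-bis(benzyloxy)phenoxy]propoxy}diphenylsilane
Conditions: NaH, BnBr, Bu4NI (cat.), THF/DMF, 0 °C
Reagents that add atoms: benzyl bromide, BrCc1ccccc1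
Why: Williamson benzylation of the secondary alkoxide; the tert-butyldiphenylsilyl group is chosen because it resists 1,2-migration under these conditions better than smaller silyl groups.

Step 12
Reactants: 17 tert-butyl{(2R,3R)-2-(benzyloxy)-3-Ar-3-[4-Cat-3,5-bis(benzyloxy)phenoxy]propoxy}diphenylsilane
Product: 18 (2R,3R)-2-(benzyloxy)-3-Ar-3-[4-Cat-3,5-bis(benzyloxy)phenoxy]propan-1-ol
Conditions: Bu4NF, AcOH, THF, rt
Reagents that add atoms: none
Why: Buffered fluoride desilylation of the primary silyl ether; all ethers and stereocentres are untouched.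

Step 13
Reactants: 18 (2R,3R)-2-(benzyloxy)-3-Ar-3-[4-Cat-3,5-bis(benzyloxy)phenoxy]propan-1-ol
Product: 19 (2S,3R)-2-(benzyloxy)-3-Ar-3-[4-Cat-3,5-bis(benzyloxy)phenoxy]propanal
Conditions: Dess–Martin periodinane, NaHCO3, CH2Cl2, 0 °C → rt
Reagents that add atoms: none
Why: Dess–Martin oxidation of the primary alcohol under buffered, non-epimerising conditions; the α-benzyloxy aldehyde is used at once without chromatography (the descriptor at C2 changes to S only because the formyl group outranks C3).

Step 14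
Reactants: 19 (2S,3R)-2-(benzyloxy)-3-Ar-3-[4-Cat-3,5-bis(benzyloxy)phenoxy]propanal; 3 2-ethoxyethanol
Product: 21 deca-O-benzyl-4β-(2-ethoxyethoxy)-catechin-(4α→6)-epicatechin, via flavan-4-ol 20 (not isolated)
Conditions: BF3·OEt2 (0.5 equiv), 4 Å MS, CH2Cl2 (5 mM), −78 °C; then 3 (20 equiv), −78 → −20 °C; Et3N
Reagents that add atoms: none
Why: BF3 binds the aldehyde oxygen, and the ortho carbon of the aryl ether ring, activated by one ortho ether oxygen, one ortho benzyloxy and one para benzyloxy group, attacks the carbonyl carbon; rearomatisation gives flavan-4-ol 20 with the new C4–C4a bond. The closest known reaction type is the acid-mediated Friedel–Crafts hydroxyalkylation of 3-aryloxypropanals to chroman-4-ols, followed by the acid-catalysed alcohol exchange that is routine at C4 of flavans. Ring C of unit 2 closes in a 6-exo-trig mode, the carbonyl oxygen remaining outside the ring. The carbinol configuration at C4 of 20 is not controlled and does not matter: on adding 3 the 4-ol ionises to the ring-A-stabilised cation, which the alcohol captures trans to the axial C3 benzyloxy group to give the 4β ether, and this centre is ionised again in step 18. The selectivity the step needs is regiochemical, and the substrate secures it by symmetry: the two ortho carbons are equivalent, so only the 4→6-linked dimer can form. Chemoselectivity over ring B (which would close a five-membered ring from a far less nucleophilic carbon) and over ring A of unit 1 (which would need a macrocycle) follows from the six-membered transition state onto the most electron-rich carbon. High dilution, low temperature and the large excess of 3 are meant to suppress arylation of a second molecule by the C4 cation. C2 and C3 are not involved, provided ring closure at −78 °C is faster than enolisation of the aldehyde.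

Step 15
Reactants: 22 (−)-epicatechin
Product: 23 5,7,3′,4′-tetra-O-benzyl-(−)-epicatechin
Conditions: BnBr, K2CO3, DMF, 0 °C → rt
Reagents that add atoms: benzyl bromide, BrCc1ccccc1
Why: Williamson etherification of the four phenols with a weak base, as in step 1.

Step 16
Reactants: 23 5,7,3′,4′-tetra-O-benzyl-(−)-epicatechin; 3 2-ethoxyethanol
Product: 24 (2R,3R,4S)-4-(2-ethoxyethoxy)-5,7,3′,4′-tetra-O-benzylepicatechin
Conditions: DDQ, CH2Cl2, rt
Reagents that add atoms: none
Why: DDQ oxidation at C4 with capture of the cation by the alcohol trans to the axial C3 hydroxyl, as in step 2.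

Step 17
Reactants: 24 (2R,3R,4S)-4-(2-ethoxyethoxy)-5,7,3′,4′-tetra-O-benzylepicatechin; 23 5,7,3′,4′-tetra-O-benzyl-(−)-epicatechin
Product: 25 octa-O-benzyl-epicatechin-(4β→8)-epicatechin
Conditions: 23 (4 equiv), TMSOTf (cat.), CH2Cl2, −78 °C
Reagents that add atoms: none
Why: Lewis-acid-catalysed SN1 Friedel–Crafts coupling: C8 of the excess nucleophile captures the C4 cation trans to the axial C3 oxygen, giving the 4β→8 dimer; excess 23 suppresses higher oligomers and is recovered.

Step 18
Reactants: 21 deca-O-benzyl-4β-(2-ethoxyethoxy)-catechin-(4α→6)-epicatechin; 25 octa-O-benzyl-epicatechin-(4β→8)-epicatechin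
Product: 26 octadeca-O-benzyl derivative of the target
Conditions: 25 (3 equiv), TMSOTf (0.5 equiv), CH2Cl2, −78 → −40 °C
Reagents that add atoms: none
Why: SN1 Friedel–Crafts coupling: TMSOTf ionises the C4 ether of unit 2, and C8 of the upper unit of 25, the most nucleophilic and least hindered ring A carbon, captures the cation. The axial C3 benzyloxy group of the 2,3-cis ring directs attack to the opposite face, setting C4 of unit 2 as 4β; excess 25 competes with self-condensation and is recovered.

Step 19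
Reactants: 26 octadeca-O-benzyl derivative of the target
Product: 27 CNP0228086.1
Conditions: H2 (1 atm), Pd(OH)2 on carbon, THF/MeOH/H2O, rt
Reagents that add atoms: none
Why: Hydrogenolysis of all 18 benzyl ethers under neutral conditions; no stereocentre is touched and the interflavan bonds are stable.

## Compound list

1 | (+)-catechin, (2R,3S)-2-(3,4-dihydroxyphenyl)chromane-3,5,7-triol | Oc1cc(O)c2c(c1)O[C@H](c1ccc(O)c(O)c1)[C@@H](O)C2 | starting material
2 | 5,7,3′,4′-tetra-O-benzyl-(+)-catechin, (2R,3S)-5,7-bis(benzyloxy)-2-[3,4-bis(benzyloxy)phenyl]chroman-3-ol | c9ccccc9COc1cc(OCc9ccccc9)c2c(c1)O[C@H](c1ccc(OCc9ccccc9)c(OCc9ccccc9)c1)[C@@H](O)C2 | intermediate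
3 | 2-ethoxyethanol | OCCOCC | starting material
4 | (2R,3S,4S)-5,7-bis(benzyloxy)-2-[3,4-bis(benzyloxy)phenyl]-4-(2-ethoxyethoxy)chroman-3-ol (4β ether, cis to the C3 hydroxyl) | c9ccccc9COc1cc(OCc9ccccc9)c2c(c1)O[C@H](c1ccc(OCc9ccccc9)c(OCc9ccccc9)c1)[C@@H](O)[C@H]2OCCOCC | intermediate
5 | (2R,3S,4S)-3,5,7-tris(benzyloxy)-2-[3,4-bis(benzyloxy)phenyl]-4-(2-ethoxyethoxy)chromane | c9ccccc9COc1cc(OCc9ccccc9)c2c(c1)O[C@H](c1ccc(OCc9ccccc9)c(OCc9ccccc9)c1)[C@@H](OCc9ccccc9)[C@H]2OCCOCC | intermediate
6 | 3,5-bis(benzyloxy)phenol | Oc1cc(OCc9ccccc9)cc(OCc9ccccc9)c1 | starting material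
7 | [3,5-bis(benzyloxy)phenoxy]tri(propan-2-yl)silane | CC(C)[Si](C(C)C)(C(C)C)Oc1cc(OCc9ccccc9)cc(OCc9ccccc9)c1 | intermediate
8 | [4-Cat-3,5-bis(benzyloxy)phenoxy]tri(propan-2-yl)silane (penta-O-benzylcatechin carrying at C4α a 2,6-bis(benzyloxy)-4-(triisopropylsilyloxy)phenyl group) | c9ccccc9COc1cc(OCc9ccccc9)c2c(c1)O[C@H](c1ccc(OCc9ccccc9)c(OCc9ccccc9)c1)[C@@H](OCc9ccccc9)[C@@H]2c1c(OCc9ccccc9)cc(O[Si](C(C)C)(C(C)C)C(C)C)cc1OCc9ccccc9 | intermediate
9 | 4-Cat-3,5-bis(benzyloxy)phenol | c9ccccc9COc1cc(OCc9ccccc9)c2c(c1)O[C@H](c1ccc(OCc9ccccc9)c(OCc9ccccc9)c1)[C@@H](OCc9ccccc9)[C@@H]2c1c(OCc9ccccc9)cc(O)cc1OCc9ccccc9 | intermediate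
10 | 4-bromo-1,2-bis(benzyloxy)benzene | Brc1ccc(OCc9ccccc9)c(OCc9ccccc9)c1 | starting material
11 | (R)-2,3-O-isopropylideneglyceraldehyde, (4R)-2,2-dimethyl-1,3-dioxolane-4-carbaldehyde | O=C[C@H]1COC(C)(C)O1 | starting material
12 | [3,4-bis(benzyloxy)phenyl]magnesium bromide | Br[Mg]c1ccc(OCc9ccccc9)c(OCc9ccccc9)c1 | intermediate
13 | (S)-[3,4-bis(benzyloxy)phenyl][(4R)-2,2-dimethyl-1,3-dioxolan-4-yl]methanol (anti adduct) | O[C@@H](c1ccc(OCc9ccccc9)c(OCc9ccccc9)c1)[C@H]1COC(C)(C)O1 | intermediate
14 | (4R)-4-{(R)-[3,4-bis(benzyloxy)phenyl][4-Cat-3,5-bis(benzyloxy)phenoxy]methyl}-2,2-dimethyl-1,3-dioxolane | c9ccccc9COc1cc(OCc9ccccc9)c2c(c1)O[C@H](c1ccc(OCc9ccccc9)c(OCc9ccccc9)c1)[C@@H](OCc9ccccc9)[C@@H]2c1c(OCc9ccccc9)cc(cc1OCc9ccccc9)O[C@H](c1ccc(OCc9ccccc9)c(OCc9ccccc9)c1)[C@H]1COC(C)(C)O1 | intermediate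
15 | (2R,3R)-3-[3,4-bis(benzyloxy)phenyl]-3-[4-Cat-3,5-bis(benzyloxy)phenoxy]propane-1,2-diol | c9ccccc9COc1cc(OCc9ccccc9)c2c(c1)O[C@H](c1ccc(OCc9ccccc9)c(OCc9ccccc9)c1)[C@@H](OCc9ccccc9)[C@@H]2c1c(OCc9ccccc9)cc(cc1OCc9ccccc9)O[C@H](c1ccc(OCc9ccccc9)c(OCc9ccccc9)c1)[C@H](O)CO | intermediate
16 | (2R,3R)-3-[3,4-bis(benzyloxy)phenyl]-3-[4-Cat-3,5-bis(benzyloxy)phenoxy]-1-(tert-butyldiphenylsilyloxy)propan-2-ol | c9ccccc9COc1cc(OCc9ccccc9)c2c(c1)O[C@H](c1ccc(OCc9ccccc9)c(OCc9ccccc9)c1)[C@@H](OCc9ccccc9)[C@@H]2c1c(OCc9ccccc9)cc(cc1OCc9ccccc9)O[C@H](c1ccc(OCc9ccccc9)c(OCc9ccccc9)c1)[C@H](O)CO[Si](c1ccccc1)(c1ccccc1)C(C)(C)C | intermediate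
17 | tert-butyl{(2R,3R)-2-(benzyloxy)-3-[3,4-bis(benzyloxy)phenyl]-3-[4-Cat-3,5-bis(benzyloxy)phenoxy]propoxy}diphenylsilane | c9ccccc9COc1cc(OCc9ccccc9)c2c(c1)O[C@H](c1ccc(OCc9ccccc9)c(OCc9ccccc9)c1)[C@@H](OCc9ccccc9)[C@@H]2c1c(OCc9ccccc9)cc(cc1OCc9ccccc9)O[C@H](c1ccc(OCc9ccccc9)c(OCc9ccccc9)c1)[C@H](OCc9ccccc9)CO[Si](c1ccccc1)(c1ccccc1)C(C)(C)C | intermediate
18 | (2R,3R)-2-(benzyloxy)-3-[3,4-bis(benzyloxy)phenyl]-3-[4-Cat-3,5-bis(benzyloxy)phenoxy]propan-1-ol | c9ccccc9COc1cc(OCc9ccccc9)c2c(c1)O[C@H](c1ccc(OCc9ccccc9)c(OCc9ccccc9)c1)[C@@H](OCc9ccccc9)[C@@H]2c1c(OCc9ccccc9)cc(cc1OCc9ccccc9)O[C@H](c1ccc(OCc9ccccc9)c(OCc9ccccc9)c1)[C@H](OCc9ccccc9)CO | intermediate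
19 | (2S,3R)-2-(benzyloxy)-3-[3,4-bis(benzyloxy)phenyl]-3-[4-Cat-3,5-bis(benzyloxy)phenoxy]propanal | c9ccccc9COc1cc(OCc9ccccc9)c2c(c1)O[C@H](c1ccc(OCc9ccccc9)c(OCc9ccccc9)c1)[C@@H](OCc9ccccc9)[C@@H]2c1c(OCc9ccccc9)cc(cc1OCc9ccccc9)O[C@H](c1ccc(OCc9ccccc9)c(OCc9ccccc9)c1)[C@H](OCc9ccccc9)C=O | intermediate
20 | deca-O-benzyl-catechin-(4α→6)-epicatechin-4-ol (flavan-4-ol of unit 2, either C4 epimer) | c9ccccc9COc1cc(OCc9ccccc9)c2c(c1)O[C@H](c1ccc(OCc9ccccc9)c(OCc9ccccc9)c1)[C@@H](OCc9ccccc9)[C@@H]2c1c(OCc9ccccc9)cc2c(c1OCc9ccccc9)C(O)[C@@H](OCc9ccccc9)[C@@H](c1ccc(OCc9ccccc9)c(OCc9ccccc9)c1)O2 | intermediate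
21 | deca-O-benzyl-4β-(2-ethoxyethoxy)-catechin-(4α→6)-epicatechin (ether on C4 of unit 2, trans to its C3 benzyloxy group) | c9ccccc9COc1cc(OCc9ccccc9)c2c(c1)O[C@H](c1ccc(OCc9ccccc9)c(OCc9ccccc9)c1)[C@@H](OCc9ccccc9)[C@@H]2c1c(OCc9ccccc9)cc2c(c1OCc9ccccc9)[C@H](OCCOCC)[C@@H](OCc9ccccc9)[C@@H](c1ccc(OCc9ccccc9)c(OCc9ccccc9)c1)O2 | intermediate
22 | (−)-epicatechin, (2R,3R)-2-(3,4-dihydroxyphenyl)chromane-3,5,7-triol | Oc1cc(O)c2c(c1)O[C@H](c1ccc(O)c(O)c1)[C@H](O)C2 | starting material
23 | 5,7,3′,4′-tetra-O-benzyl-(−)-epicatechin | c9ccccc9COc1cc(OCc9ccccc9)c2c(c1)O[C@H](c1ccc(OCc9ccccc9)c(OCc9ccccc9)c1)[C@H](O)C2 | intermediate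
24 | (2R,3R,4S)-5,7-bis(benzyloxy)-2-[3,4-bis(benzyloxy)phenyl]-4-(2-ethoxyethoxy)chroman-3-ol (4β ether, trans to the C3 hydroxyl) | c9ccccc9COc1cc(OCc9ccccc9)c2c(c1)O[C@H](c1ccc(OCc9ccccc9)c(OCc9ccccc9)c1)[C@H](O)[C@H]2OCCOCC | intermediate
25 | 5,7,3′,4′-tetra-O-benzylepicatechin-(4β→8)-5,7,3′,4′-tetra-O-benzylepicatechin | c1c(OCc9ccccc9)cc(OCc9ccccc9)c3c1O[C@H](c1ccc(OCc9ccccc9)c(OCc9ccccc9)c1)[C@H](O)[C@H]3c1c(OCc9ccccc9)cc(OCc9ccccc9)c3c1O[C@H](c1ccc(OCc9ccccc9)c(OCc9ccccc9)c1)[C@H](O)C3 | intermediate
26 | octadeca-O-benzyl tetramer; the 3-hydroxyl of each of the two lower epicatechin units is free | c9ccccc9COc1cc(OCc9ccccc9)c2c(c1)O[C@H](c1ccc(OCc9ccccc9)c(OCc9ccccc9)c1)[C@@H](OCc9ccccc9)[C@@H]2c1c(OCc9ccccc9)cc2c(c1OCc9ccccc9)[C@H](c1c(OCc9ccccc9)cc(OCc9ccccc9)c3c1O[C@H](c1ccc(OCc9ccccc9)c(OCc9ccccc9)c1)[C@H](O)[C@H]3c1c(OCc9ccccc9)cc(OCc9ccccc9)c3c1O[C@H](c1ccc(OCc9ccccc9)c(OCc9ccccc9)c1)[C@H](O)C3)[C@@H](OCc9ccccc9)[C@@H](c1ccc(OCc9ccccc9)c(OCc9ccccc9)c1)O2 | intermediate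
27 | CNP0228086.1 | Oc1cc(O)c2c(c1)O[C@H](c1ccc(O)c(O)c1)[C@@H](O)[C@@H]2c1c(O)cc2c(c1O)[C@H](c1c(O)cc(O)c3c1O[C@H](c1ccc(O)c(O)c1)[C@H](O)[C@H]3c1c(O)cc(O)c3c1O[C@H](c1ccc(O)c(O)c1)[C@H](O)C3)[C@@H](O)[C@@H](c1ccc(O)c(O)c1)O2 | target

## Step count and risks

Total: 19 steps. Longest linear sequence: 14 steps from (+)-catechin (steps 1, 2, 3, 5, 6, 8, 9, 10, 11, 12, 13, 14, 18, 19). Steps 4, 7 and 15–17 are side branches.

**Step 14 (key step).** The most likely failure is intermolecular arylation. Flavan-4-ol 20 ionises under the Lewis acid before the alcohol is present, and its cation is captured by a ring A carbon of a second molecule, leading to oligomers. A slow closure would also allow enolisation of the α-benzyloxy aldehyde and erosion at C3. Fallback: setting out from 19, the aldehyde is first converted with 3, PPTS and MgSO4 into the bis(2-ethoxyethyl) acetal F1. TMSOTf (cat.) in CH2Cl2 at −78 °C, with a little added 3, then ionises one alkoxy group, and the oxocarbenium ion is attacked by the same ortho carbon. The same C4–C4a bond and ring form, but the C4 ether is in place at the moment of closure and no free 4-ol is exposed to acid. The sequence rejoins the route at 21.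

**Step 5.** The most likely failure is loss of regiocontrol: capture of the cation at a carbon ortho to the silyloxy group, which is statistically favoured two to one and electronically comparable. Some attack cis to the C3 substituent is also possible. Fallback: setting out from 5, the cation is captured by phloroglucinol itself (excess, THF/CH2Cl2, TMSOTf), which is symmetric, to give the 4α-(2,4,6-trihydroxyphenyl) adduct F2. TIPSCl and imidazole then silylate the one hydroxyl not flanked by the flavan, giving the para-silyl ether F3. BnBr and anhydrous K2CO3 in acetone benzylate the two remaining hydroxyls, and the sequence rejoins the route at 8.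

**Step 7.** The most likely failure is poor facial selectivity, with competing chelation by the dioxolane oxygen giving much syn epimer. Fallback: setting out from 13 as its mixture of carbinol epimers, MnO2 in CH2Cl2 oxidises the benzylic alcohol to the aryl ketone F4. Chelation-controlled reduction with Zn(BH4)2 in Et2O at −30 °C delivers hydride to the ketone held in a five-membered chelate and returns the anti carbinol, rejoining the route at 13. The stereocentre is then set by reduction, not by C–C bond formation.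

**Step 8.** The most likely failure is ionisation of the alkoxyphosphonium intermediate of the electron-rich benzylic alcohol when capture by the bulky phenol 9 is slow, eroding the inversion. Fallback: the order of bond formation is changed. Setting out from 13, the Mitsunobu reaction is run with the small, unhindered phenol 6 in excess to give the 3,5-bis(benzyloxy)phenyl ether F5. Unit 1 is then attached by TMSOTf-catalysed Friedel–Crafts reaction of 5 with F5 at −78 °C, para to the branched alkoxy group, whose bulk screens the ortho carbons. The sequence rejoins the route at 14.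

**Step 18.** The most likely failure is self-condensation of the electrophile through the free ring A carbons of 21 (C6 and C8 of unit 1, C8 of unit 2), or capture at C6 of unit 3. Fallback: setting out from 21, NBS (3 equiv, CH2Cl2, −20 °C) brominates these three carbons to give the tribromide F6, whose A rings are deactivated as nucleophiles. F6 is coupled with a near-equimolar amount of 25 under TMSOTf to give the tribromo tetramer F7. Hydrogenolysis over Pd(OH)2 on carbon with Et3N removes the bromine atoms together with the benzyl groups, and the sequence comes back at 27.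

## Further compounds

F1 | step 14 | bis(2-ethoxyethyl) acetal of aldehyde 19 | c9ccccc9COc1cc(OCc9ccccc9)c2c(c1)O[C@H](c1ccc(OCc9ccccc9)c(OCc9ccccc9)c1)[C@@H](OCc9ccccc9)[C@@H]2c1c(OCc9ccccc9)cc(cc1OCc9ccccc9)O[C@H](c1ccc(OCc9ccccc9)c(OCc9ccccc9)c1)[C@H](OCc9ccccc9)C(OCCOCC)OCCOCC
F2 | step 5 | 2-Cat-benzene-1,3,5-triol (penta-O-benzylcatechin carrying a 2,4,6-trihydroxyphenyl group at C4α) | c9ccccc9COc1cc(OCc9ccccc9)c2c(c1)O[C@H](c1ccc(OCc9ccccc9)c(OCc9ccccc9)c1)[C@@H](OCc9ccccc9)[C@@H]2c1c(O)cc(O)cc1O
F3 | step 5 | 2-Cat-5-(triisopropylsilyloxy)benzene-1,3-diol | c9ccccc9COc1cc(OCc9ccccc9)c2c(c1)O[C@H](c1ccc(OCc9ccccc9)c(OCc9ccccc9)c1)[C@@H](OCc9ccccc9)[C@@H]2c1c(O)cc(O[Si](C(C)C)(C(C)C)C(C)C)cc1O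
F4 | step 7 | [3,4-bis(benzyloxy)phenyl][(4R)-2,2-dimethyl-1,3-dioxolan-4-yl]methanone | O=C(c1ccc(OCc9ccccc9)c(OCc9ccccc9)c1)[C@H]1COC(C)(C)O1
F5 | step 8 | (4R)-4-{(R)-[3,4-bis(benzyloxy)phenyl][3,5-bis(benzyloxy)phenoxy]methyl}-2,2-dimethyl-1,3-dioxolane | c1c(OCc9ccccc9)cc(OCc9ccccc9)cc1O[C@H](c1ccc(OCc9ccccc9)c(OCc9ccccc9)c1)[C@H]1COC(C)(C)O1
F6 | step 18 | tribromide of 21 (bromine at C6 and C8 of unit 1 and at C8 of unit 2) | c9ccccc9COc1c(Br)c(OCc9ccccc9)c2c(c1Br)O[C@H](c1ccc(OCc9ccccc9)c(OCc9ccccc9)c1)[C@@H](OCc9ccccc9)[C@@H]2c1c(OCc9ccccc9)c(Br)c2c(c1OCc9ccccc9)[C@H](OCCOCC)[C@@H](OCc9ccccc9)[C@@H](c1ccc(OCc9ccccc9)c(OCc9ccccc9)c1)O2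
F7 | step 18 | tribromide of 26 (bromine at C6 and C8 of unit 1 and at C8 of unit 2) | c9ccccc9COc1c(Br)c(OCc9ccccc9)c2c(c1Br)O[C@H](c1ccc(OCc9ccccc9)c(OCc9ccccc9)c1)[C@@H](OCc9ccccc9)[C@@H]2c1c(OCc9ccccc9)c(Br)c2c(c1OCc9ccccc9)[C@H](c1c(OCc9ccccc9)cc(OCc9ccccc9)c3c1O[C@H](c1ccc(OCc9ccccc9)c(OCc9ccccc9)c1)[C@H](O)[C@H]3c1c(OCc9ccccc9)cc(OCc9ccccc9)c3c1O[C@H](c1ccc(OCc9ccccc9)c(OCc9ccccc9)c1)[C@H](O)C3)[C@@H](OCc9ccccc9)[C@@H](c1ccc(OCc9ccccc9)c(OCc9ccccc9)c1)O2
A1 | alternative 1 | macrocyclic azelate of the octa-O-benzyl unit 3–unit 4 dimer | c1c(OCc9ccccc9)cc(OCc9ccccc9)c3c1O[C@H](c1ccc(OCc9ccccc9)c(OCc9ccccc9)c1)[C@H](OC(=O)CCCCCCCC(=O)O[C@@H]4Cc5c(OCc9ccccc9)cc(OCc9ccccc9)c6c5O[C@@H]4c1ccc(OCc9ccccc9)c(OCc9ccccc9)c1)[C@H]36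
A2 | alternative 1 | open azelate diester linking O3 of 4β-(2-ethoxyethoxy)-tetra-O-benzylepicatechin to O3 of tetra-O-benzylepicatechin | c9ccccc9COc1cc(OCc9ccccc9)c2c(c1)O[C@H](c1ccc(OCc9ccccc9)c(OCc9ccccc9)c1)[C@H](OC(=O)CCCCCCCC(=O)O[C@@H]3Cc4c(OCc9ccccc9)cc(OCc9ccccc9)cc4O[C@@H]3c1ccc(OCc9ccccc9)c(OCc9ccccc9)c1)[C@H]2OCCOCC
A3 | alternative 2 | protected tetramer with unit 1 as a 4-aryl-4H-chromene (flav-2-ene) and bromine at C8 of unit 2 | c9ccccc9COc1cc(OCc9ccccc9)c2c(c1)OC(c1ccc(OCc9ccccc9)c(OCc9ccccc9)c1)=C[C@@H]2c1c(OCc9ccccc9)c(Br)c2c(c1OCc9ccccc9)[C@H](c1c(OCc9ccccc9)cc(OCc9ccccc9)c3c1O[C@H](c1ccc(OCc9ccccc9)c(OCc9ccccc9)c1)[C@H](OCc9ccccc9)[C@H]3c1c(OCc9ccccc9)cc(OCc9ccccc9)c3c1O[C@H](c1ccc(OCc9ccccc9)c(OCc9ccccc9)c1)[C@H](OCc9ccccc9)C3)[C@@H](OCc9ccccc9)[C@@H](c1ccc(OCc9ccccc9)c(OCc9ccccc9)c1)O2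
A4 | alternative 2 | protected tetramer in which ring C of unit 1 is a seven-membered cyclic sulfone (O–CH(aryl)–SO2–CH2–CH(aryl)), configuration at the carbon between oxygen and sulfur not defined | c9ccccc9COc1cc(OCc9ccccc9)c2c(c1)OC(c1ccc(OCc9ccccc9)c(OCc9ccccc9)c1)S(=O)(=O)C[C@@H]2c1c(OCc9ccccc9)c(Br)c2c(c1OCc9ccccc9)[C@H](c1c(OCc9ccccc9)cc(OCc9ccccc9)c3c1O[C@H](c1ccc(OCc9ccccc9)c(OCc9ccccc9)c1)[C@H](OCc9ccccc9)[C@H]3c1c(OCc9ccccc9)cc(OCc9ccccc9)c3c1O[C@H](c1ccc(OCc9ccccc9)c(OCc9ccccc9)c1)[C@H](OCc9ccccc9)C3)[C@@H](OCc9ccccc9)[C@@H](c1ccc(OCc9ccccc9)c(OCc9ccccc9)c1)O2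
A5 | alternative 3 | benzylated unit 3–unit 4 dimer with a free 3-hydroxyl on unit 3 | c1c(OCc9ccccc9)cc(OCc9ccccc9)c3c1O[C@H](c1ccc(OCc9ccccc9)c(OCc9ccccc9)c1)[C@H](O)[C@H]3c1c(OCc9ccccc9)cc(OCc9ccccc9)c3c1O[C@H](c1ccc(OCc9ccccc9)c(OCc9ccccc9)c1)[C@H](OCc9ccccc9)C3
A6 | alternative 3 | trans-epoxide: 3,5-bis(benzyloxy)phenyl ether of an aryl(oxiranyl)methanol whose other epoxide carbon carries C8 of penta-O-benzylepicatechin | c1c(OCc9ccccc9)cc(OCc9ccccc9)cc1O[C@H](c1ccc(OCc9ccccc9)c(OCc9ccccc9)c1)[C@@H]2O[C@H]2c1c(OCc9ccccc9)cc(OCc9ccccc9)c3c1O[C@H](c1ccc(OCc9ccccc9)c(OCc9ccccc9)c1)[C@H](OCc9ccccc9)C3
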